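## Retrosynthetic overview

1. Propolin B comes in the last step from its tetra-MOM/TES-protected form, which already holds all 25 carbons, the E-alkene and the single stereocentre C2.
2. The key disconnection is C1' (ring B)–C2 (ring C). It leads back to a ring-B arene that carries only C1'–H and to flat, achiral 5,7-bis(MOM)chromone. Forward, it is one flask with three components (arene, B2pin2, chromone) and two catalytic cycles: iridium C–H borylation at C1', then rhodium-catalysed enantioselective 1,4-addition to C2.
3. Enabling feature: before the union, ring B is a 1,2,3-trisubstituted benzene (O3', O4', chain at C5'). C1'–H is therefore its only C–H flanked by two C–H bonds (C2'–H, C6'–H), and it is the one a sterically governed borylation takes. C2 is the β-carbon of the vinylogous ester O1–C2=C3–C4=O of ring C, a prochiral acceptor already at the oxidation level of the flavanone.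
4. The ring-B arene comes from catechol bis-MOM ether (directed ortho-lithiation at the future C5') and an E-allylic bromide. The bromide is made from geranyl acetate by hydration of the distal alkene.
5. Ring order: no ring is built. Ring B comes from catechol, and rings A and C come together from 5,7-dihydroxychromone. Ring C only passes from a planar pyranone to the chiral dihydropyranone in the key step.

Key step: step 7

Assumption: geranyl acetate (E), catechol and 5,7-dihydroxychromone are taken as commercial, and the sense of induction in step 7 is assigned by analogy with 2-cyclohexenone, where (S)-configured biaryl bisphosphines give (S)-3-aryl ketones, the spatial equivalent of (2S) in a flavanone.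

## Route

Step 1
Reactants: 1 geranyl acetate, (2E)-3,7-dimethylocta-2,6-dien-1-yl acetate
Product: 4 (2E)-3,7-dimethyloct-2-ene-1,7-diol, via organomercurial 2 (not isolated), via hydroxy acetate 3 (not isolated)
Conditions: Hg(OAc)2 (1.0 equiv), THF/H2O 1:1, 0 °C to rt; then 3 M aq. NaOH, NaBH4, 0 °C; then MeOH, rt
Reagents that add atoms: water, O; Hg(OAc)2, CC(=O)O[Hg]OC(C)=O (its HgOAc group stays only in 2)
Why: Oxymercuration–demercuration is a Markovnikov hydration that should take the 6,7-alkene first because the 2,3-alkene is deactivated by the allylic acetoxy group, and the alkaline demercuration medium then saponifies the acetate without touching the E-alkene.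

Step 2
Reactants: 4 (2E)-3,7-dimethyloct-2-ene-1,7-diol
Product: 5 (6E)-8-bromo-2,6-dimethyloct-6-en-2-ol
Conditions: NBS (1.3 equiv), Me2S (1.5 equiv), CH2Cl2, −20 °C; then 4, −20 to 0 °C
Reagents that add atoms: N-bromosuccinimide, O=C1CCC(=O)N1Br
Why: In the Corey–Kim halogenation only the alkoxysulfonium salt of the primary allylic alcohol is displaced by bromide (SN2, no allylic shift), while the tertiary alcohol is returned on work-up and the pre-complexed NBS leaves the E-alkene alone.

Step 3
Reactants: 5 (6E)-8-bromo-2,6-dimethyloct-6-en-2-ol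
Product: 6 {[(6E)-8-bromo-2,6-dimethyloct-6-en-2-yl]oxy}triethylsilane
Conditions: TESOTf (1.2 equiv), 2,6-lutidine (1.6 equiv), CH2Cl2, −78 to −20 °C
Reagents that add atoms: triethylsilyl triflate, CC[Si](CC)(CC)OS(=O)(=O)C(F)(F)F
Why: Silyl triflate silylation is fast enough for a tertiary alcohol at low temperature, the hindered base is not alkylated by the allylic bromide, and the acidic O–H is thereby masked for the organolithium and iridium steps.

Step 4
Reactants: 7 catechol (benzene-1,2-diol)
Product: 8 1,2-bis(methoxymethoxy)benzene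
Conditions: NaH (2.4 equiv), MOMCl (2.4 equiv), DMF, 0 °C to rt
Reagents that add atoms: chloromethyl methyl ether, COCCl
Why: Williamson-type O-alkylation of the bis-phenoxide gives the bis-acetal, which later serves as the directing group for lithiation and as a steric shield in the borylation.

Step 5
Reactants: 8 1,2-bis(methoxymethoxy)benzene; 6 {[(6E)-8-bromo-2,6-dimethyloct-6-en-2-yl]oxy}triethylsilane
Product: 10 1,2-bis(methoxymethoxy)-3-[(2E)-3,7-dimethyl-7-(triethylsilyloxy)oct-2-en-1-yl]benzene, via aryllithium 9 (not isolated)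
Conditions: 8 (1.3 equiv), n-BuLi (1.2 equiv), THF, 0 °C to rt; then CuBr·SMe2 (10 mol %), 6 (1.0 equiv), −78 °C to rt
Reagents that add atoms: n-butyllithium, [Li]CCCC (its lithium stays only in 9)
Why: Directed ortho-metalation places lithium beside an OMOM group (both such sites are equivalent), and the copper-catalysed allylic substitution should occur at the unhindered α-carbon of the primary bromide, the γ-carbon being fully substituted, with retention of the E geometry.

Step 6
Reactants: 11 5,7-dihydroxy-4H-chromen-4-one
Product: 12 5,7-bis(methoxymethoxy)-4H-chromen-4-one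
Conditions: NaH (2.5 equiv), MOMCl (2.6 equiv), DMF, 0 °C to rt
Reagents that add atoms: chloromethyl methyl ether, COCCl
Why: Williamson-type O-alkylation, in which full deprotonation with NaH also breaks the hydrogen bond of the 5-OH to C4=O, removes both acidic phenols that would otherwise turn the chromone into an unreactive phenoxide in step 7.

Step 7
Reactants: 10 1,2-bis(methoxymethoxy)-3-[(2E)-3,7-dimethyl-7-(triethylsilyloxy)oct-2-en-1-yl]benzene; 12 5,7-bis(methoxymethoxy)-4H-chromen-4-one
Product: 14 (2S)-2-{3,4-bis(methoxymethoxy)-5-[(2E)-3,7-dimethyl-7-(triethylsilyloxy)oct-2-en-1-yl]phenyl}-5,7-bis(methoxymethoxy)-2,3-dihydro-4H-chromen-4-one, via arylboronate 13 (not isolated)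
Conditions: 10 (1.4 equiv), B2pin2 (0.75 equiv), [Ir(OMe)(cod)]2 (1 mol %), dtbpy (4,4'-di-tert-butyl-2,2'-bipyridine, 2 mol %), MTBE, 80 °C, sealed; cool, H2O; then 12 (1.0 equiv), premixed [RhCl(C2H4)2]2 (3 mol %)/(S)-MeO-F12-BIPHEP [(S)-6,6'-dimethoxybiphenyl-2,2'-diylbis(bis(3,4,5-trifluorophenyl)phosphine), 6.5 mol %] in toluene, aq. KOH (0.3 equiv), 35 °C
Reagents that add atoms: bis(pinacolato)diboron, CC1(C)OB(OC1(C)C)B1OC(C)(C)C(C)(C)O1 (its boryl group stays only in 13)
Why: Ir(dtbpy)(Bpin)3 (trivalent iridium) cleaves the least hindered aryl C–H bond of 10 to give 13, which transmetalates with the help of hydroxide to Rh(OH)(L) (monovalent rhodium, L = the bisphosphine); the aryl–rhodium species inserts C2=C3 of 12 with the aryl group going to C2, and water protonates the oxa-π-allyl rhodium enolate at C3 and returns Rh(OH)(L). The closest known reaction types are the one-flask C–H borylation/rhodium 1,4-addition sequence on enones (Hartwig–Miyaura borylation followed by Hayashi–Miyaura addition) and the asymmetric Hayashi–Miyaura addition of arylboron reagents to chromones with electron-poor biaryl bisphosphines or chiral dienes. No ring is closed: rings A and C enter intact with 12, and ring C merely passes from the planar pyranone to the dihydropyranone, already at the ketone level of the target. C2, the only stereocentre, is controlled by the ligand alone: the (S)-biaryl backbone shields the Si face of C2 in the bound chromone, so the aryl group migrates to the Re face and gives 2S, the same spatial sense as the (S)-3-arylcyclohexanones formed from 2-cyclohexenone with (S)-configured biaryl bisphosphines. Site selectivity among the three aryl C–H bonds of 10 is secured by its 1,2,3-substitution (C4–H lies next to the chain, C6–H next to OMOM, and only C5–H, the future C1', has two C–H neighbours), the trisubstituted alkene is too hindered for borylation, hydroboration or aryl–rhodium insertion, and 1,2-addition is held back by the 5-OMOM group beside C4=O. Substoichiometric KOH, buffered by the boron by-product, and the low temperature should keep ring C from opening by retro-oxa-Michael reaction, and any protodeboronated aryl group simply returns as 10.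

Step 8
Reactants: 14 (2S)-2-{3,4-bis(methoxymethoxy)-5-[(2E)-3,7-dimethyl-7-(triethylsilyloxy)oct-2-en-1-yl]phenyl}-5,7-bis(methoxymethoxy)-2,3-dihydro-4H-chromen-4-one
Product: 16 propolin B, (2S)-2-{3,4-dihydroxy-5-[(2E)-7-hydroxy-3,7-dimethyloct-2-en-1-yl]phenyl}-5,7-dihydroxy-2,3-dihydro-4H-chromen-4-one, via tetrakis(trimethylsilyl) ether 15 (not isolated)
Conditions: TMSOTf (10 equiv), 2,2'-bipyridyl (15 equiv), CH3CN, 0 °C to rt; then H2O; then aq. HCl to pH 1–2, THF, rt; work-up at pH 5–6
Reagents that add atoms: trimethylsilyl triflate, C[Si](C)(C)OS(=O)(=O)C(F)(F)F (its silyl groups stay only in 15)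
Why: The silyl triflate/bipyridyl acetal exchange turns aryl MOM ethers into aryl TMS ethers without free acid, and brief dilute-acid hydrolysis then frees the four phenols and the tertiary alcohol under conditions too mild to close the C4' oxygen onto the chain alkene, ionise the tertiary alcohol or open ring C, so C2 should keep its configuration.

## Compound list

1 | geranyl acetate, (2E)-3,7-dimethylocta-2,6-dien-1-yl acetate | C/C(=C\COC(C)=O)CCC=C(C)C | starting material
2 | (2E)-6-(acetoxymercurio)-7-hydroxy-3,7-dimethyloct-2-en-1-yl acetate (racemic at C6) | C/C(=C\COC(C)=O)CCC([Hg]OC(C)=O)C(C)(C)O | intermediate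
3 | (2E)-7-hydroxy-3,7-dimethyloct-2-en-1-yl acetate | C/C(=C\COC(C)=O)CCCC(C)(C)O | intermediate
4 | (2E)-3,7-dimethyloct-2-ene-1,7-diol | C/C(=C\CO)CCCC(C)(C)O | intermediate
5 | (6E)-8-bromo-2,6-dimethyloct-6-en-2-ol | C/C(=C\CBr)CCCC(C)(C)O | intermediate
6 | {[(6E)-8-bromo-2,6-dimethyloct-6-en-2-yl]oxy}triethylsilane | C/C(=C\CBr)CCCC(C)(C)O[Si](CC)(CC)CC | intermediate
7 | catechol | Oc1ccccc1O | starting material
8 | 1,2-bis(methoxymethoxy)benzene | COCOc1ccccc1OCOC | intermediate
9 | [2,3-bis(methoxymethoxy)phenyl]lithium | [Li]c1cccc(OCOC)c1OCOC | intermediate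
10 | 1,2-bis(methoxymethoxy)-3-[(2E)-3,7-dimethyl-7-(triethylsilyloxy)oct-2-en-1-yl]benzene | C/C(=C\Cc1cccc(OCOC)c1OCOC)CCCC(C)(C)O[Si](CC)(CC)CC | intermediate
11 | 5,7-dihydroxy-4H-chromen-4-one | O=c1ccoc2cc(O)cc(O)c12 | starting material
12 | 5,7-bis(methoxymethoxy)-4H-chromen-4-one | O=c1ccoc2cc(OCOC)cc(OCOC)c12 | intermediate
13 | 2-{3,4-bis(methoxymethoxy)-5-[(2E)-3,7-dimethyl-7-(triethylsilyloxy)oct-2-en-1-yl]phenyl}-4,4,5,5-tetramethyl-1,3,2-dioxaborolane | C/C(=C\Cc1cc(B2OC(C)(C)C(C)(C)O2)cc(OCOC)c1OCOC)CCCC(C)(C)O[Si](CC)(CC)CC | intermediate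
14 | (2S)-2-{3,4-bis(methoxymethoxy)-5-[(2E)-3,7-dimethyl-7-(triethylsilyloxy)oct-2-en-1-yl]phenyl}-5,7-bis(methoxymethoxy)-2,3-dihydro-4H-chromen-4-one | C/C(=C\Cc1cc([C@@H]2CC(=O)c3c(OCOC)cc(OCOC)cc3O2)cc(OCOC)c1OCOC)CCCC(C)(C)O[Si](CC)(CC)CC | intermediate
15 | (2S)-2-{5-[(2E)-3,7-dimethyl-7-(triethylsilyloxy)oct-2-en-1-yl]-3,4-bis(trimethylsilyloxy)phenyl}-5,7-bis(trimethylsilyloxy)-2,3-dihydro-4H-chromen-4-one | C/C(=C\Cc1cc([C@@H]2CC(=O)c3c(O[Si](C)(C)C)cc(O[Si](C)(C)C)cc3O2)cc(O[Si](C)(C)C)c1O[Si](C)(C)C)CCCC(C)(C)O[Si](CC)(CC)CC | intermediate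
16 | propolin B, (2S)-2-{3,4-dihydroxy-5-[(2E)-7-hydroxy-3,7-dimethyloct-2-en-1-yl]phenyl}-5,7-dihydroxy-2,3-dihydro-4H-chromen-4-one | C/C(=C\Cc1cc([C@@H]2CC(=O)c3c(O)cc(O)cc3O2)cc(O)c1O)CCCC(C)(C)O | target

## Step count and risks

Total step count: 8.
Longest linear sequence: 6 (steps 1, 2, 3, 5, 7, 8).

**Step 7.** Four processes may go wrong:
- a racemic background addition by rhodium that has picked up residual cod or dtbpy from the borylation;
- slow transmetalation of the pinacol ester, so that protodeboronation takes over;
- β-oxygen elimination from the rhodium enolate;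
- hydroxide-induced opening of ring C with loss of configurational purity.

The fallback sets out from 10 and comes back at 14. It gives up the one-flask relay for a stepwise, base-free union under another metal. The borylation is run alone and 13 is isolated. NaIO4/NH4OAc in acetone/H2O cleaves the pinacol ester to the free arylboronic acid F1. This acid is then added to 12 with Pd(OCOCF3)2, (R)-t-BuPyOx, NH4PF6 and H2O in ClCH2CH2Cl at 60 °C. This is the known asymmetric conjugate addition of arylboronic acids to chromones by cationic divalent palladium (carbopalladation, then protonolysis of the palladium enolate). It needs no base and meets no iridium residues. The (R)-ligand is chosen because the (S)-ligand gives the (R)-3-aryl ketones from cyclic enones.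

**Step 8.** Four processes may go wrong:
- incomplete exchange at the chelated 5-OMOM group;
- acid-induced attack of the C4' oxygen on the chain alkene;
- ionisation of the tertiary alcohol;
- opening of ring C with erosion of configurational purity.

The fallback sets out from 10 and 11 and comes back at 16. It exchanges the acetals for fluoride-labile silyl groups before the stereocentre exists.
- Compound 10 is treated with TMSOTf/2,2'-bipyridyl in CH3CN to give the bis(trimethylsilyl) ether F2.
- Neutral water hydrolyses it to the catechol F3, with the TES group kept.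
- TBSCl/imidazole in DMF gives the bis-TBS ether F4.
- Compound 11 with TBSOTf/2,6-lutidine in CH2Cl2 gives the bis-TBS chromone F5.
- The one-flask sequence of step 7, run without KOH and with preformed [Rh(OH)((S)-MeO-F12-BIPHEP)]2, leads by way of the arylboronate F6 to the pentasilyl flavanone F7.
- Et3N·3HF in THF at rt removes all five silyl groups and gives 16 with no acetal cleavage at the chiral stage.

**Step 5.** Three processes may go wrong:
- attack at the γ-carbon, which gives the branched allyl isomer;
- homocoupling of the allylic bromide by halogen–metal exchange;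
- partial loss of alkene geometry.

The fallback sets out from 8 and comes back at 10. It replaces the organolithium substitution by a palladium-catalysed Suzuki–Miyaura allyl–aryl coupling. Compound 8 is lithiated to 9 as before and quenched with i-PrOBpin to give the ortho-boronate F8. This boronate is coupled with 6 using PdCl2(dppf) and K3PO4 in THF/H2O at 50 °C. Reductive elimination from the π-allyl complex of divalent palladium takes place at the less substituted terminus and should keep the E geometry.

## Further compounds

F1 | step 7 | {3,4-bis(methoxymethoxy)-5-[(2E)-3,7-dimethyl-7-(triethylsilyloxy)oct-2-en-1-yl]phenyl}boronic acid | C/C(=C\Cc1cc(B(O)O)cc(OCOC)c1OCOC)CCCC(C)(C)O[Si](CC)(CC)CC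
F2 | step 8 | 3-[(2E)-3,7-dimethyl-7-(triethylsilyloxy)oct-2-en-1-yl]-1,2-bis(trimethylsilyloxy)benzene | C/C(=C\Cc1cccc(O[Si](C)(C)C)c1O[Si](C)(C)C)CCCC(C)(C)O[Si](CC)(CC)CC
F3 | step 8 | 3-[(2E)-3,7-dimethyl-7-(triethylsilyloxy)oct-2-en-1-yl]benzene-1,2-diol | C/C(=C\Cc1cccc(O)c1O)CCCC(C)(C)O[Si](CC)(CC)CC
F4 | step 8 | 1,2-bis(tert-butyldimethylsilyloxy)-3-[(2E)-3,7-dimethyl-7-(triethylsilyloxy)oct-2-en-1-yl]benzene | C/C(=C\Cc1cccc(O[Si](C)(C)C(C)(C)C)c1O[Si](C)(C)C(C)(C)C)CCCC(C)(C)O[Si](CC)(CC)CC
F5 | step 8 | 5,7-bis(tert-butyldimethylsilyloxy)-4H-chromen-4-one | O=c1ccoc2cc(O[Si](C)(C)C(C)(C)C)cc(O[Si](C)(C)C(C)(C)C)c12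
F6 | step 8 | 2-{3,4-bis(tert-butyldimethylsilyloxy)-5-[(2E)-3,7-dimethyl-7-(triethylsilyloxy)oct-2-en-1-yl]phenyl}-4,4,5,5-tetramethyl-1,3,2-dioxaborolane | C/C(=C\Cc1cc(B2OC(C)(C)C(C)(C)O2)cc(O[Si](C)(C)C(C)(C)C)c1O[Si](C)(C)C(C)(C)C)CCCC(C)(C)O[Si](CC)(CC)CC
F7 | step 8 | (2S)-2-{3,4-bis(tert-butyldimethylsilyloxy)-5-[(2E)-3,7-dimethyl-7-(triethylsilyloxy)oct-2-en-1-yl]phenyl}-5,7-bis(tert-butyldimethylsilyloxy)-2,3-dihydro-4H-chromen-4-one | C/C(=C\Cc1cc([C@@H]2CC(=O)c3c(O[Si](C)(C)C(C)(C)C)cc(O[Si](C)(C)C(C)(C)C)cc3O2)cc(O[Si](C)(C)C(C)(C)C)c1O[Si](C)(C)C(C)(C)C)CCCC(C)(C)O[Si](CC)(CC)CC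
F8 | step 5 | 2-[2,3-bis(methoxymethoxy)phenyl]-4,4,5,5-tetramethyl-1,3,2-dioxaborolane | COCOc1cccc(B2OC(C)(C)C(C)(C)O2)c1OCOC
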